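**Retrosynthetic overview**

1. Last C–C bond: C4 of the upper unit to C6 of the lower unit, by anti Friedel–Crafts opening of the 2,3-cis-3,4-epoxyflavan 15 with ring D of the bis-silylated flavan-3,4-diol 17. Compound 17 is made from the same epoxide 15, so one monomer line serves both halves.
2. Epoxide 15 comes from the (2S)-flav-3-ene 13 by bromohydrin formation anti to the 2-aryl group and base closure. The single stereocenter C2 thus relays the configuration to C3 (oxygen cis to aryl) and C4 (nucleophile anti to oxygen) in both units.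
3. Key disconnection (ring C, bonds O1–C8a and C3–C4): benzyl sulfide 5 (ring A plus C4) and (R)-aryloxirane 8 (O1–C2–C3 plus ring B) give 4-sulfanylflavan 11 in one anionic operation. Sulfoxide elimination then gives 13.
4. Enabling feature: in ring A the oxygen-bearing C8a is ortho to C4a, which carries the benzylic C4, and C8a lies between C8–O and C4a (no ortho hydrogen). A C4 carbanion and a C8a–F ipso electrophile therefore match the O1–C2–C3 unit of an oxirane whose C2 already holds O1, the ring-B aryl group and the (R) configuration.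
5. Ring order: rings A and B are bought; ring C of the monomer is closed in step 6; the oxirane in step 8; the pyran ring of the lower unit is the same ring C, brought in through 17 in step 11.

Key step: step 6

Remark (assumption): the target is read from its SMILES as epioritin-(4β→6)-epioritin-4β-ol, both flavan units (2R), 2,3-cis and 3,4-trans. Compounds 1 and 6 are taken as commercial.

**Route**

Step 1
Reactants: 1 2-fluoro-3,4-dimethoxybenzaldehyde
Product: 2 2-fluoro-3,4-dihydroxybenzaldehyde
Conditions: BBr3, CH2Cl2, −78 °C → 20 °C; then H2O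
Reagents that add atoms: none
Why: Lewis-acid cleavage of aryl methyl ethers (BBr3 demethylation) should free both phenols and leave the aryl fluoride and the aldehyde untouched; no stereocenter is formed.

Step 2
Reactants: 2 2-fluoro-3,4-dihydroxybenzaldehyde
Product: 3 3,4-bis(benzyloxy)-2-fluorobenzaldehyde
Conditions: BnBr, K2CO3, DMF, 50 °C
Reagents that add atoms: benzyl bromide, BrCc1ccccc1
Why: Williamson etherification of both phenols; benzyl ethers are chosen because they survive the organolithium, alkoxide and Lewis-acid steps and leave by hydrogenolysis at the end.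

Step 3
Reactants: 3 3,4-bis(benzyloxy)-2-fluorobenzaldehyde
Product: 4 [3,4-bis(benzyloxy)-2-fluorophenyl]methanol
Conditions: NaBH4, MeOH/THF, 0 °C
Reagents that add atoms: none
Why: borohydride reduction of an aromatic aldehyde to the benzylic alcohol; no stereocenter is formed.

Step 4
Reactants: 4 [3,4-bis(benzyloxy)-2-fluorophenyl]methanol
Product: 5 1,2-bis(benzyloxy)-3-fluoro-4-[(phenylsulfanyl)methyl]benzene
Conditions: PhSSPh, PBu3, THF, 20 °C
Reagents that add atoms: diphenyl disulfide, c1ccc(SSc2ccccc2)cc1
Why: Hata-type deoxygenative thioetherification (disulfide and trialkylphosphine; SN2 of thiolate on the alkoxyphosphonium ion) should convert the primary benzylic alcohol into the sulfide under neutral conditions that spare the benzyl ethers.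

Step 5
Reactants: 6 2-bromo-1-[4-(benzyloxy)phenyl]ethanone
Product: 8 (2R)-2-[4-(benzyloxy)phenyl]oxirane, via bromohydrin 7 (not isolated)
Conditions: BH3·SMe2, (R)-2-methyl-CBS-oxazaborolidine (10 mol %), THF, 0 °C; then 2 M NaOH, 20 °C
Reagents that add atoms: none
Why: Corey–Bakshi–Shibata reduction followed by Williamson-type oxirane closure; the (R)-catalyst should deliver hydride to the ketone face that gives the (R)-bromohydrin, and the closure at the CH2Br carbon does not touch that stereocenter.

Step 6
Reactants: 5 1,2-bis(benzyloxy)-3-fluoro-4-[(phenylsulfanyl)methyl]benzene; 8 (2R)-2-[4-(benzyloxy)phenyl]oxirane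
Product: 11 (2S)-7,8-bis(benzyloxy)-2-[4-(benzyloxy)phenyl]-4-(phenylsulfanyl)chromane as a mixture of C4 epimers, via benzyllithium 9 (not isolated), via lithium alkoxide 10 (not isolated)
Conditions: n-BuLi, THF, −78 °C; 8, DMPU, −78 °C → 20 °C; then potassium tert-butoxide, 60 °C
Reagents that add atoms: none
Why: Deprotonation of 5 at the benzylic carbon flanked by sulfur and ring A gives benzyllithium 9, which opens oxirane 8 by SN2 attack at its unsubstituted carbon (C3–C4 bond; alkylation of a lithiated benzyl sulfide with an epoxide) and so unmasks the C2 alkoxide 10; after lithium–potassium exchange this alkoxide displaces fluoride at C8a by addition–elimination through a Meisenheimer-type adduct (O1–C8a bond; intramolecular SNAr etherification of an unactivated aryl fluoride, the closest precedent being base-mediated chroman formation from 3-(2-fluorophenyl)propan-1-ols). Ring C closes as a six-membered ring in the exo mode with respect to the attacked C8a=C8 bond, and no other ring size can compete because 10 holds a single alkoxide. C2 is not formed here: it comes from 8, is touched by neither bond formation and is therefore kept; C4 is formed without control, which is harmless because step 7 makes it sp2. The step needs attack at the terminal and not the benzylic oxirane carbon, which the hindered, charge-delocalised carbanion under Lewis-acid-free conditions with DMPU should secure, and substitution at C8a only, which is secured because C8a lies between the C8 benzyloxy group and C4a, so that no ortho hydrogen is available for an aryne pathway.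

Step 7
Reactants: 11 (2S)-7,8-bis(benzyloxy)-2-[4-(benzyloxy)phenyl]-4-(phenylsulfanyl)chromane
Product: 13 (2S)-7,8-bis(benzyloxy)-2-[4-(benzyloxy)phenyl]-2H-chromene, via sulfoxide 12 (not isolated)
Conditions: m-CPBA (1.0 equiv), CH2Cl2, −78 °C; then NaHCO3, toluene, 80 °C, dark
Reagents that add atoms: none
Why: sulfide oxidation and thermal syn elimination of the benzylic sulfoxide (sulfoxide pyrolysis) can only use the C3 hydrogens and should give the C3=C4 alkene from both C4 epimers; C2 is not involved, and moderate temperature and exclusion of light guard it against electrocyclic ring opening of the chromene.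

Step 8
Reactants: 13 (2S)-7,8-bis(benzyloxy)-2-[4-(benzyloxy)phenyl]-2H-chromene
Product: 15 (2R,3R,4R)-7,8-bis(benzyloxy)-2-[4-(benzyloxy)phenyl]-3,4-epoxychromane (oxirane oxygen cis to the 2-aryl group), via bromohydrin 14 (not isolated)
Conditions: NBS, THF/H2O, 0 °C, dark; then aq. KOH, 0 °C; base-washed work-up, used crude
Reagents that add atoms: water, O
Why: bromohydrin formation and base-induced oxirane closure: bromine should add to C3 on the face anti to the 2-aryl group and water to the benzylic C4 anti to bromine, and the C4 alkoxide then displaces bromide with inversion at C3, so the oxirane ends up on the face of the 2-aryl group (substrate control from C2; this is the face that direct epoxidation would not reach).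

Step 9
Reactants: 15 (2R,3R,4R)-7,8-bis(benzyloxy)-2-[4-(benzyloxy)phenyl]-3,4-epoxychromane
Product: 16 (2R,3R,4S)-7,8-bis(benzyloxy)-2-[4-(benzyloxy)phenyl]chromane-3,4-diol (2,3-cis-3,4-trans)
Conditions: KOH, DMSO/H2O, 50 °C
Reagents that add atoms: water, O
Why: SN2 opening of the epoxide by hydroxide at the benzylic C4 with inversion should set the 4β-hydroxy group trans to the 3-hydroxy group, which stays cis to the 2-aryl group.

Step 10
Reactants: 16 (2R,3R,4S)-7,8-bis(benzyloxy)-2-[4-(benzyloxy)phenyl]chromane-3,4-diol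
Product: 17 (2R,3S,4S)-7,8-bis(benzyloxy)-2-[4-(benzyloxy)phenyl]-3,4-bis[(tert-butyldimethylsilyl)oxy]chromane (same spatial arrangement as 16)
Conditions: TBSOTf, 2,6-lutidine, CH2Cl2, 0 °C → 20 °C
Reagents that add atoms: tert-butyldimethylsilyl trifluoromethanesulfonate, CC(C)(C)[Si](C)(C)OS(=O)(=O)C(F)(F)F
Why: silyl triflate silylation of both secondary alcohols keeps them from acting as oxygen nucleophiles in step 11 and shields the benzylic C4–O bond during the hydrogenolysis of step 12; no stereocenter is changed.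

Step 11
Reactants: 15 (2R,3R,4R)-7,8-bis(benzyloxy)-2-[4-(benzyloxy)phenyl]-3,4-epoxychromane; 17 (2R,3S,4S)-7,8-bis(benzyloxy)-2-[4-(benzyloxy)phenyl]-3,4-bis[(tert-butyldimethylsilyl)oxy]chromane
Product: 18 hexa-O-benzyl ether of the target carrying tert-butyldimethylsilyl ethers on the 3- and 4-hydroxy groups of the lower unit
Conditions: 17 (2.5 equiv), BF3·OEt2 (0.2 equiv), CH2Cl2, −78 °C, slow addition of 15; → −40 °C
Reagents that add atoms: none
Why: Lewis-acid-promoted Friedel–Crafts arylation of a benzylic epoxide: C6 of ring D of 17 (ortho to the 7-benzyloxy group, para to the ring oxygen, and far less hindered than C5) should attack C4 anti to the oxirane oxygen, which sets the upper C4 aryl group trans to the new 3-hydroxy group while that hydroxy group stays cis to the 2-aryl group; excess 17 suppresses self-condensation of 15.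

Step 12
Reactants: 18 hexa-O-benzyl bis-O-silyl dimer
Product: 19 target carrying tert-butyldimethylsilyl ethers on the 3- and 4-hydroxy groups of the lower unit
Conditions: H2 (1 atm), Pd(OH)2/C, EtOAc/THF, 20 °C
Reagents that add atoms: none
Why: hydrogenolysis of the six aryl benzyl ethers; the interflavan bond, the two C2–O bonds and the benzylic silyl ether are expected to persist under neutral conditions, which is why the benzylic hydroxy group of the lower unit is kept silylated here.

Step 13
Reactants: 19 bis-O-silyl hexaphenol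
Product: 20 epioritin-(4β→6)-epioritin-4β-ol (target)
Conditions: Bu4NF, AcOH, THF, 0 °C → 20 °C, argon
Reagents that add atoms: none
Why: fluoride-mediated desilylation buffered with acetic acid should release the 3,4-diol of the lower unit without base- or acid-induced ionisation at its benzylic C4 and without oxidation of the pyrogallol-type rings.

**Compound list**

1 | 2-fluoro-3,4-dimethoxybenzaldehyde | COc1ccc(C=O)c(F)c1OC | starting material
2 | 2-fluoro-3,4-dihydroxybenzaldehyde | Oc1ccc(C=O)c(F)c1O | intermediate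
3 | 3,4-bis(benzyloxy)-2-fluorobenzaldehyde | O=Cc1ccc(OCc2ccccc2)c(OCc2ccccc2)c1F | intermediate
4 | [3,4-bis(benzyloxy)-2-fluorophenyl]methanol | OCc1ccc(OCc2ccccc2)c(OCc2ccccc2)c1F | intermediate
5 | 1,2-bis(benzyloxy)-3-fluoro-4-[(phenylsulfanyl)methyl]benzene | Fc1c(CSc2ccccc2)ccc(OCc2ccccc2)c1OCc1ccccc1 | intermediate
6 | 2-bromo-1-[4-(benzyloxy)phenyl]ethanone | O=C(CBr)c1ccc(OCc2ccccc2)cc1 | starting material
7 | (1R)-2-bromo-1-[4-(benzyloxy)phenyl]ethanol | O[C@@H](CBr)c1ccc(OCc2ccccc2)cc1 | intermediate
8 | (2R)-2-[4-(benzyloxy)phenyl]oxirane | C(Oc1ccc(cc1)[C@@H]1CO1)c1ccccc1 | intermediate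
9 | [3,4-bis(benzyloxy)-2-fluorophenyl](phenylsulfanyl)methyllithium | [Li]C(Sc1ccccc1)c1ccc(OCc2ccccc2)c(OCc2ccccc2)c1F | intermediate
10 | lithium (1S)-1-[4-(benzyloxy)phenyl]-3-[3,4-bis(benzyloxy)-2-fluorophenyl]-3-(phenylsulfanyl)propan-1-olate | [Li]O[C@@H](CC(Sc1ccccc1)c1ccc(OCc2ccccc2)c(OCc2ccccc2)c1F)c1ccc(OCc2ccccc2)cc1 | intermediate
11 | (2S)-7,8-bis(benzyloxy)-2-[4-(benzyloxy)phenyl]-4-(phenylsulfanyl)chromane, C4 epimers | C(c1ccccc1)Oc1ccc([C@H]2Oc3c(ccc(OCc4ccccc4)c3OCc3ccccc3)C(Sc3ccccc3)C2)cc1 | intermediate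
12 | (2S)-7,8-bis(benzyloxy)-2-[4-(benzyloxy)phenyl]-4-(phenylsulfinyl)chromane, stereoisomers at C4 and S | C(c1ccccc1)Oc1ccc([C@H]2Oc3c(ccc(OCc4ccccc4)c3OCc3ccccc3)C(S(=O)c3ccccc3)C2)cc1 | intermediate
13 | (2S)-7,8-bis(benzyloxy)-2-[4-(benzyloxy)phenyl]-2H-chromene | C(c1ccccc1)Oc1ccc([C@H]2Oc3c(ccc(OCc4ccccc4)c3OCc3ccccc3)C=C2)cc1 | intermediate
14 | (2R,3S,4R)-3-bromo-7,8-bis(benzyloxy)-2-[4-(benzyloxy)phenyl]chroman-4-ol (Br trans to 2-aryl, OH trans to Br) | C(c1ccccc1)Oc1ccc([C@H]2Oc3c(ccc(OCc4ccccc4)c3OCc3ccccc3)[C@@H](O)[C@@H]2Br)cc1 | intermediate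
15 | (2R,3R,4R)-7,8-bis(benzyloxy)-2-[4-(benzyloxy)phenyl]-3,4-epoxychromane (oxirane oxygen cis to the 2-aryl group) | C(c1ccccc1)Oc1ccc([C@H]2Oc3c(ccc(OCc4ccccc4)c3OCc3ccccc3)[C@H]4O[C@@H]24)cc1 | intermediate
16 | (2R,3R,4S)-7,8-bis(benzyloxy)-2-[4-(benzyloxy)phenyl]chromane-3,4-diol (2,3-cis-3,4-trans) | C(c1ccccc1)Oc1ccc([C@H]2Oc3c(ccc(OCc4ccccc4)c3OCc3ccccc3)[C@H](O)[C@H]2O)cc1 | intermediate
17 | (2R,3S,4S)-7,8-bis(benzyloxy)-2-[4-(benzyloxy)phenyl]-3,4-bis[(tert-butyldimethylsilyl)oxy]chromane (2,3-cis-3,4-trans) | C(c1ccccc1)Oc1ccc([C@H]2Oc3c(ccc(OCc4ccccc4)c3OCc3ccccc3)[C@H](O[Si](C)(C)C(C)(C)C)[C@H]2O[Si](C)(C)C(C)(C)C)cc1 | intermediate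
18 | hexa-O-benzyl ether of the target with TBS ethers on the lower 3- and 4-hydroxy groups; upper unit (2R), 3-OH cis to the 2-aryl group, C4 bonded trans to 3-OH to C6 of the lower unit, which is 17 | C(c5ccccc5)Oc1ccc([C@H]2Oc3c(ccc(OCc5ccccc5)c3OCc5ccccc5)[C@H](c3cc4c(c(OCc5ccccc5)c3OCc5ccccc5)O[C@H](c3ccc(OCc5ccccc5)cc3)[C@H](O[Si](C)(C)C(C)(C)C)[C@H]4O[Si](C)(C)C(C)(C)C)[C@H]2O)cc1 | intermediate
19 | target with TBS ethers on the 3- and 4-hydroxy groups of the lower unit | Oc1ccc([C@H]2Oc3c(ccc(O)c3O)[C@H](c3cc4c(c(O)c3O)O[C@H](c3ccc(O)cc3)[C@H](O[Si](C)(C)C(C)(C)C)[C@H]4O[Si](C)(C)C(C)(C)C)[C@H]2O)cc1 | intermediate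
20 | epioritin-(4β→6)-epioritin-4β-ol, CNP0391561.3 | Oc1ccc([C@H]2Oc3c(ccc(O)c3O)[C@H](c3cc4c(c(O)c3O)O[C@H](c3ccc(O)cc3)[C@H](O)[C@H]4O)[C@H]2O)cc1 | target

**Step count and risks**

Total steps: 13. Longest linear sequence: 12 steps (1 → 2 → 3 → 4 → 5 → 11 → 13 → 15 → 16 → 17 → 18 → 19 → 20).

Steps most likely to fail:

1. Step 6 (key step). The ring closure onto the electron-rich aryl fluoride may be slower than base-induced decay of the benzylic sulfide anion, or the oxirane may be opened in part at its benzylic carbon. The fallback sets out from oxirane 8 and aldehyde 3 and comes back at flavene 13; it forms O1–C8a by a formyl-activated substitution and C3=C4 by metathesis in separate steps. Oxirane 8 would be homologated with dimethylsulfonium methylide (Me3S+ I−, n-BuLi, THF, −10 °C → 20 °C) to (1S)-1-[4-(benzyloxy)phenyl]prop-2-en-1-ol F1. Its sodium alkoxide (NaH, DMF, 0 °C) should displace the fluoride of 3, which the ortho formyl group activates, to give 3,4-bis(benzyloxy)-2-{[(1S)-1-[4-(benzyloxy)phenyl]prop-2-en-1-yl]oxy}benzaldehyde F2. Wittig methylenation (Ph3PCH3Br, potassium tert-butoxide, THF) would give the styrene 1,2-bis(benzyloxy)-3-{[(1S)-1-[4-(benzyloxy)phenyl]prop-2-en-1-yl]oxy}-4-ethenylbenzene F3. Ring-closing metathesis (second-generation Grubbs catalyst, CH2Cl2, 40 °C) would then give 13, and the route continues at step 8.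

2. Step 8. Bromination may go to ring A instead of the alkene, the facial selectivity may be poor, or the very labile benzylic oxirane may open during closure or isolation. The fallback sets out from 13 and comes back at diol 16. Hydroboration–oxidation (BH3·THF; then NaOH, H2O2), with boron entering C3 anti to the 2-aryl group, would give (2R,3S)-7,8-bis(benzyloxy)-2-[4-(benzyloxy)phenyl]chroman-3-ol F4 (2,3-trans). Dess–Martin oxidation would give (2R)-7,8-bis(benzyloxy)-2-[4-(benzyloxy)phenyl]chroman-3-one F5. Reduction with LiBH(s-Bu)3 (THF, −78 °C), hydride anti to the 2-aryl group, would give (2R,3R)-7,8-bis(benzyloxy)-2-[4-(benzyloxy)phenyl]chroman-3-ol F6 (2,3-cis). Benzylic oxidation with DDQ in CH2Cl2/H2O, with water adding to the C4 cation anti to the 3-hydroxy group, would give 16. Compound 16 then enters step 10 as before and, activated at its 4-hydroxy group by BF3·OEt2, takes the place of 15 in step 11.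

3. Step 11. Hydride shift in the activated epoxide (rearrangement to the flavan-3-one), self-condensation of 15 through its own ring A, or attack by the wrong position of 17 may compete with the wanted arylation. The fallback sets out from 15 and comes back at 18. Opening of 15 with thiophenol (PhSH, catalytic Et3N, THF, 0 °C; SN2 at C4) would give the stable (2R)-7,8-bis(benzyloxy)-2-[4-(benzyloxy)phenyl]-4-(phenylsulfanyl)chroman-3-ol F7 (3-OH cis to 2-aryl, 4-sulfanyl trans to 3-OH), which can be purified. Thiophilic activation (AgBF4, THF/CH2Cl2, 0 °C) in the presence of excess 17 would release the C4 cation under conditions that leave the silyl ethers alone, and capture by C6 of ring D anti to the 3-hydroxy group would give 18.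

**Further compounds**

F1 | step 6 | (1S)-1-[4-(benzyloxy)phenyl]prop-2-en-1-ol | C=C[C@H](O)c1ccc(OCc2ccccc2)cc1
F2 | step 6 | 3,4-bis(benzyloxy)-2-{[(1S)-1-[4-(benzyloxy)phenyl]prop-2-en-1-yl]oxy}benzaldehyde | C=C[C@H](Oc1c(C=O)ccc(OCc2ccccc2)c1OCc1ccccc1)c1ccc(OCc2ccccc2)cc1
F3 | step 6 | 1,2-bis(benzyloxy)-3-{[(1S)-1-[4-(benzyloxy)phenyl]prop-2-en-1-yl]oxy}-4-ethenylbenzene | C=C[C@H](Oc1c(C=C)ccc(OCc2ccccc2)c1OCc1ccccc1)c1ccc(OCc2ccccc2)cc1
F4 | step 8 | (2R,3S)-7,8-bis(benzyloxy)-2-[4-(benzyloxy)phenyl]chroman-3-ol | C(c1ccccc1)Oc1ccc([C@H]2Oc3c(ccc(OCc4ccccc4)c3OCc3ccccc3)C[C@@H]2O)cc1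
F5 | step 8 | (2R)-7,8-bis(benzyloxy)-2-[4-(benzyloxy)phenyl]chroman-3-one | C(c1ccccc1)Oc1ccc([C@H]2Oc3c(ccc(OCc4ccccc4)c3OCc3ccccc3)CC2=O)cc1
F6 | step 8 | (2R,3R)-7,8-bis(benzyloxy)-2-[4-(benzyloxy)phenyl]chroman-3-ol | C(c1ccccc1)Oc1ccc([C@H]2Oc3c(ccc(OCc4ccccc4)c3OCc3ccccc3)C[C@H]2O)cc1
F7 | step 11 | (2R)-7,8-bis(benzyloxy)-2-[4-(benzyloxy)phenyl]-4-(phenylsulfanyl)chroman-3-ol, 2,3-cis-3,4-trans | C(c1ccccc1)Oc1ccc([C@H]2Oc3c(ccc(OCc4ccccc4)c3OCc3ccccc3)[C@H](Sc3ccccc3)[C@H]2O)cc1
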